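The runs come from a simulation for substances that don't exist; scatter was added.

By 25.0 h the free monomer of the violet run has fallen to 59.6%, from 63.6% at 10.0 h. The new flask has violet's initiator and twice its free monomer.

| flask | free monomer | initiator | remark | time |
|---|---|---|---|---|
| blue | 1 M | 50 mM | run made earlier |  |
| amber | 1 M | 75 mM | run made earlier |  |
| violet | 0.50 M | 100 mM | run made earlier |  |
| flask | 1.0 M | 100 mM |  | 20 h |

- blue (time / h: monomer in chains / %, free monomer / %): 6.00: 14.7, 85.4; 12.0: 18.0, 81.9; 20.0: 19.6, 81.1; 25.0: 19.8, 80.4
- amber (time / h: monomer in chains / %, free monomer / %): 2.00: 13.8, 86.9; 4.00: 17.7, 82.2; 10.0: 22.9, 75.9; 25.0: 26.3, 73.5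
- violet (time / h: monomer in chains / %, free monomer / %): 2.00: 24.5, 75.3; 4.00: 30.5, 68.7; 10.0: 36.9, 63.6; 25.0: 39.9, 59.6

(scatter of a reading: 0.3 percentage points)

- the average divides the monomer in chains by the number of chains begun, living and dead together
- what was read earlier has a scatter of 0.3 percentage points, one standard deviation
- the earlier runs do not show the number of chains; that part of a forecast is a guess

1. average number of monomer units in a chain (chains begun, living or dead) at 20 h
2. part of the free monomer that has reacted at 20 h

1. Suppose chains grow at a living end born from the initiator. Free monomer then falls pseudo-first-order, and the logarithm of its fall should scale with the initiator charge. Per unit of initiator, that logarithm at the last reading is 4.36 M⁻¹ in blue, 4.11 M⁻¹ in amber and 5.18 M⁻¹ in violet.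

2. Objection: violet stands higher than amber, so this is no constant.

3. Perhaps each initiator takes one free monomer as it starts a chain, and that loss is not first-order. With M the monomer charge, N the initiator charge and m the free monomer read, I take the growth logarithm per initiator, G = ln[(M − N)/m]/N. It reads 3.34 M⁻¹ in blue, 3.07 M⁻¹ in amber and 2.94 M⁻¹ in violet, so these readings now fall from run to run as the initiator charge rises.

4. Violet's G on the flask gives a reacted part c of 33.0%. If each initiator begins one chain, the average is 3.29.

5. Objection: G was read at 25.0 h, later than 20 h, so my c may stand high. The one monomer per initiator also remains a guess.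

The forecast gives a reacted part of 32% and an average of 4.2, and says of its chains “Chain count is a guess”. My average is lower than its 4.2, and my c is higher than its 32%.

The flask gives a reacted part of 31.6% and an average of 3.16.

    free monomer + living end → monomer in chains + living end, rate k1*[living end]*[free monomer] (k = 0.610 M⁻¹ h⁻¹)
    living end → dead end B (k = 0.129 h⁻¹)
    free monomer + initiator → living end + monomer in chains (k = 3.78 M⁻¹ h⁻¹)
    2 living end → dead end A (k = 1.03 M⁻¹ h⁻¹)

The flask's own G at 20 h reads 2.74 M⁻¹. On the neighbour flask with 0.40 M of initiator, violet's G gives c = 81.5%, but that flask gives 68.3% and an average of 1.71. Its own G reads 1.59 M⁻¹, about half of violet's. At 20.0 h that neighbour holds 0.133 M of dead end A and 0.129 M of dead end B, where this flask holds 0.0195 M and 0.0577 M.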